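**Retrosynthetic overview**
- The strategy rests on the A ring: H at C5, three adjacent oxygens at C6, C7 and C8, and C8 next to the fusion carbon C8a that carries O1. This maps onto C4–H, C3–OMe, C2–OMe and C1=O of a squarate-derived cyclobutenone attached to C5 of a 2-aryl-4-pyranone.
- Disconnections: C8 O–Me (methylation); C8–C8a (6π/4π electrocyclic sequence, back to cyclobutenone 11); cyclobutenone C4–pyranone C5 (Stille coupling of chloride 10 with stannane 7).
- Chloride 10 comes from dimethyl squarate by mono-reduction and chlorination. Stannane 7 comes from bromopyranone 6, built from 3,4-dimethoxybenzoyl chloride and a 3-bromo-4-methoxybutenone so that the halogen sits at C5 by construction.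
- Ring order: B ring purchased; C ring (pyranone) in step 2; A ring last, in step 7.

Key step: step 7

Remark: the target is an achiral flavone with no stereocentre, so no enantiocontrol is needed; the stereocentres in 9, 10, 11 and 13 are racemic and are destroyed in step 7.

**Route**

Step 1
Reactants: 1 (E)-4-methoxybut-3-en-2-one
Product: 3 (Z)-3-bromo-4-methoxybut-3-en-2-one, via dibromo ketone 2 (not isolated)
Conditions: Br2 (1.0 equiv), CH2Cl2, −78 °C; then Et3N (1.2 equiv), −78 → 0 °C
Reagents that add atoms: bromine, BrBr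
Why: Bromine adds across the electron-rich enol-ether double bond and triethylamine then removes the acidic C3 proton with loss of the C4 bromide (bromination–dehydrobromination of a β-alkoxy enone), which places the halogen on the carbon that becomes pyranone C5, the Z isomer being expected as the main one although either geometry serves.

Step 2
Reactants: 3 (Z)-3-bromo-4-methoxybut-3-en-2-one; 4 3,4-dimethoxybenzoyl chloride
Product: 6 5-bromo-2-(3,4-dimethoxyphenyl)-4H-pyran-4-one, via bromo methoxy diketone 5 (not isolated)
Conditions: 3 (2 equiv), LiHMDS (2 equiv), THF, −78 °C; 4 (1 equiv), −78 °C; quench, concentrate; TFA, CH2Cl2, rt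
Reagents that add atoms: none
Why: Kinetic deprotonation of the methyl ketone and C-acylation of the lithium enolate by the aroyl chloride (Claisen-type enolate acylation, the second equivalent of enolate absorbing the acidic diketone) gives the 1,3-diketone, whose enol oxygen then displaces methanol by acid-catalysed 6-endo addition–elimination to close the γ-pyrone with bromine at C5 and hydrogen at C3.

Step 3
Reactants: 6 5-bromo-2-(3,4-dimethoxyphenyl)-4H-pyran-4-one
Product: 7 2-(3,4-dimethoxyphenyl)-5-(tributylstannyl)-4H-pyran-4-one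
Conditions: (Bu3Sn)2 (1.5 equiv), Pd(PPh3)4 (5 mol%), PhMe, 110 °C; chromatography on Et3N-deactivated silica
Reagents that add atoms: hexabutylditin, CCCC[Sn](CCCC)(CCCC)[Sn](CCCC)(CCCC)CCCC
Why: Palladium-catalysed stannylation of the vinylic C–Br bond with a distannane (oxidative addition, Sn–Sn transmetalation, reductive elimination) is a standard entry to α-stannyl enones and tolerates the pyranone carbonyl that an organolithium route would attack.

Step 4
Reactants: 8 dimethyl squarate (3,4-dimethoxycyclobut-3-ene-1,2-dione)
Product: 9 rac-4-hydroxy-2,3-dimethoxycyclobut-2-en-1-one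
Conditions: LiAlH(OtBu)3 (1.05 equiv), THF, −78 → −20 °C; cold aq. Rochelle salt, pH 7
Reagents that add atoms: none
Why: The bulky hydride reduces one of the two equivalent squarate carbonyls by 1,2-addition and should stop there because the remaining carbonyl is a much less electrophilic vinylogous ester, the new C4 centre being racemic and of no consequence.

Step 5
Reactants: 9 rac-4-hydroxy-2,3-dimethoxycyclobut-2-en-1-one
Product: 10 rac-4-chloro-2,3-dimethoxycyclobut-2-en-1-one
Conditions: PPh3, NCS, CH2Cl2, −20 → 0 °C; short silica pad, used at once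
Reagents that add atoms: N-chlorosuccinimide, O=C1CCC(=O)N1Cl
Why: Appel-type chlorination through the alkoxyphosphonium salt replaces the allylic α-keto hydroxyl by chloride under neutral conditions, avoiding the acid that would divert this alcohol to a cyclobutenedione.

Step 6
Reactants: 7 2-(3,4-dimethoxyphenyl)-5-(tributylstannyl)-4H-pyran-4-one; 10 rac-4-chloro-2,3-dimethoxycyclobut-2-en-1-one
Product: 11 rac-4-[6-(3,4-dimethoxyphenyl)-4-oxo-4H-pyran-3-yl]-2,3-dimethoxycyclobut-2-en-1-one
Conditions: Pd2(dba)3 (2.5 mol%), tri(2-furyl)phosphine (10 mol%), CuI (10 mol%), DMF, 23 °C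
Reagents that add atoms: none
Why: In this Stille cross-coupling of a 4-chlorocyclobutenone, Pd(0) ionises the allylic C–Cl bond to an η3-oxocyclobutenyl complex, copper-assisted transmetalation delivers the pyranonyl group, and reductive elimination at the hydrogen-bearing terminus keeps the conjugated vinylogous ester, while room temperature keeps the product below its ring-opening temperature.

Step 7
Reactants: 11 rac-4-[6-(3,4-dimethoxyphenyl)-4-oxo-4H-pyran-3-yl]-2,3-dimethoxycyclobut-2-en-1-one
Product: 14 2-(3,4-dimethoxyphenyl)-8-hydroxy-6,7-dimethoxy-4H-chromen-4-one, via vinylketene 12 (not isolated), via cyclohexadienone 13 (not isolated)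
Conditions: PhMe (degassed, 0.02 M), 110 °C
Reagents that add atoms: none
Why: Heat should break the C1–C4 bond of the cyclobutenone in a conrotatory 4π opening to dienylketene 12, whose ketene carbon (old C1) then bonds to pyranone C6 in a thermal disrotatory 6π electrocyclisation over the ketene C=C, the C3=C4 alkene and the pyranone C5=C6 bond, closing the six-membered A ring at C8–C8a as dienone 13. Enolisation of 13 with loss of the C8a hydrogen gives the aromatic C8 phenol and restores the pyranone, which makes the sequence irreversible. The closest known reaction type is the thermal ring expansion of 4-aryl, 4-heteroaryl and 4-quinonyl cyclobutenones to fused phenols (Moore-type cyclobutenone benzannulation). The only stereocentre formed, C8a of 13, is transient and is erased on aromatisation, so no stereocontrol is required. The step needs site selectivity and a productive opening geometry: the pyranone carbon on the other side of the attachment point is the C4 carbonyl carbon and bears no hydrogen, so only closure at C6 can aromatise, and because the 4π opening is reversible the ketene with the pyranonyl group turned outward returns to 11 and is drained through the inward isomer.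

Step 8
Reactants: 14 2-(3,4-dimethoxyphenyl)-8-hydroxy-6,7-dimethoxy-4H-chromen-4-one
Product: 15 2-(3,4-dimethoxyphenyl)-6,7,8-trimethoxy-4H-chromen-4-one
Conditions: MeI, K2CO3, DMF, rt
Reagents that add atoms: iodomethane, CI
Why: Williamson O-methylation of the only acidic hydroxyl, the C8 phenol, completes the 6,7,8-trimethoxy pattern without touching any other group.

**Compound list**
1 | (E)-4-methoxybut-3-en-2-one | CO/C=C/C(C)=O | starting material
2 | 3,4-dibromo-4-methoxybutan-2-one (diastereomer mixture, not isolated) | COC(Br)C(Br)C(C)=O | intermediate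
3 | (Z)-3-bromo-4-methoxybut-3-en-2-one | CO/C=C(\Br)C(C)=O | intermediate
4 | 3,4-dimethoxybenzoyl chloride | COc1ccc(C(=O)Cl)cc1OC | starting material
5 | (Z)-4-bromo-1-(3,4-dimethoxyphenyl)-5-methoxypent-4-ene-1,3-dione (not isolated) | CO/C=C(\Br)C(=O)CC(=O)c1ccc(OC)c(OC)c1 | intermediate
6 | 5-bromo-2-(3,4-dimethoxyphenyl)-4H-pyran-4-one | COc1ccc(-c2cc(=O)c(Br)co2)cc1OC | intermediate
7 | 2-(3,4-dimethoxyphenyl)-5-(tributylstannyl)-4H-pyran-4-one | CCCC[Sn](CCCC)(CCCC)c1coc(-c2ccc(OC)c(OC)c2)cc1=O | intermediate
8 | dimethyl squarate | COC1=C(OC)C(=O)C1=O | starting material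
9 | rac-4-hydroxy-2,3-dimethoxycyclobut-2-en-1-one | COC1=C(OC)C(O)C1=O | intermediate
10 | rac-4-chloro-2,3-dimethoxycyclobut-2-en-1-one | COC1=C(OC)C(Cl)C1=O | intermediate
11 | rac-4-[6-(3,4-dimethoxyphenyl)-4-oxo-4H-pyran-3-yl]-2,3-dimethoxycyclobut-2-en-1-one | COC1=C(OC)C(c2coc(-c3ccc(OC)c(OC)c3)cc2=O)C1=O | intermediate
12 | (3E)-4-[6-(3,4-dimethoxyphenyl)-4-oxo-4H-pyran-3-yl]-2,3-dimethoxybuta-1,3-dien-1-one (pyranonyl cis to the ketene carbon, not isolated) | O=C=C(OC)/C(OC)=C\c1coc(-c2ccc(OC)c(OC)c2)cc1=O | intermediate
13 | rac-2-(3,4-dimethoxyphenyl)-6,7-dimethoxy-8aH-chromene-4,8-dione (not isolated) | O=C1C(OC)=C(OC)C=C2C(=O)C=C(c3ccc(OC)c(OC)c3)OC12 | intermediate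
14 | 2-(3,4-dimethoxyphenyl)-8-hydroxy-6,7-dimethoxy-4H-chromen-4-one | COc1ccc(-c2cc(=O)c3cc(OC)c(OC)c(O)c3o2)cc1OC | intermediate
15 | 2-(3,4-dimethoxyphenyl)-6,7,8-trimethoxy-4H-chromen-4-one | COc1ccc(-c2cc(=O)c3cc(OC)c(OC)c(OC)c3o2)cc1OC | target

**Step count**
Total steps: 8. Longest linear sequence: 6 steps (steps 1, 2, 3, 6, 7, 8).

**Steps most likely to fail**

Step 5. Activation of the C4 hydroxyl may lead to ionisation to an alkoxy-stabilised oxocyclobutenyl cation, followed by loss of a methyl group or chloride return at the methoxy-bearing terminus, and the chloride may decay on handling. The fallback avoids the chloride. It sets out from 9, which is acetylated (Ac2O, pyridine, cat. DMAP, CH2Cl2, 0 °C) to the less ionisable rac-4-acetoxy-2,3-dimethoxycyclobut-2-en-1-one F1. This allylic acetate is then coupled with stannane 7 under Pd(0) in the presence of chloride (Pd2(dba)3, PPh3, LiCl, DMF, rt to 40 °C; Stille coupling of an allylic acetate), and the route is rejoined at 11.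

Step 6. Transmetalation of the electron-poor α-stannyl pyranone may be slow, so that protodestannylation, homocoupling or decay of the chloride outruns the coupling, or the new bond may form at the methoxy-bearing allyl terminus. The fallback makes the same C–C bond by carbonyl addition and sets out from bromide 6 and dimethyl squarate 8. Bromine–magnesium exchange (iPrMgCl·LiCl, THF, −40 °C) should give [6-(3,4-dimethoxyphenyl)-4-oxo-4H-pyran-3-yl]magnesium chloride F2, which is added to 8 at −78 °C to give rac-4-[6-(3,4-dimethoxyphenyl)-4-oxo-4H-pyran-3-yl]-4-hydroxy-2,3-dimethoxycyclobut-2-en-1-one F3. Thermolysis (p-xylene, 140 °C, argon; Moore rearrangement, the hydroxyl rotating outward and the pyranonyl group inward) should give 2-(3,4-dimethoxyphenyl)-5,8-dihydroxy-6,7-dimethoxy-4H-chromen-4-one F4. The non-chelated C8 hydroxyl is methylated selectively (MeI 1.1 equiv, K2CO3, acetone, rt) to 2-(3,4-dimethoxyphenyl)-5-hydroxy-6,7,8-trimethoxy-4H-chromen-4-one F5. The chelated C5 hydroxyl is converted (Tf2O, pyridine, CH2Cl2, 0 °C) into 2-(3,4-dimethoxyphenyl)-6,7,8-trimethoxy-4-oxo-4H-chromen-5-yl trifluoromethanesulfonate F6, and palladium-catalysed formate reduction (Pd(OAc)2, dppf, HCO2H, Et3N, DMF, 70 °C) removes the triflate to come back at target 15.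

Step 7. The ring opening may favour the geometry with the pyranonyl group outward, and the vinylketene may then be lost to dimerisation or adventitious nucleophiles before the reversible inward pathway closes; closure onto the electron-poor pyranone C6 may also be too slow. The fallback is the classical flavone construction and sets out from acid chloride 4. Commercial 1-(2-hydroxy-3,4,5-trimethoxyphenyl)ethan-1-one F7 is acylated with 4 (pyridine, rt) to 2-acetyl-4,5,6-trimethoxyphenyl 3,4-dimethoxybenzoate F8. Baker–Venkataraman rearrangement (KOH, pyridine, 50 °C) should give 1-(3,4-dimethoxyphenyl)-3-(2-hydroxy-3,4,5-trimethoxyphenyl)propane-1,3-dione F9, and cyclodehydration (H2SO4, AcOH, 100 °C) comes back at target 15.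

**Further compounds**
F1 | step 5 | rac-4-acetoxy-2,3-dimethoxycyclobut-2-en-1-one | COC1=C(OC)C(OC(C)=O)C1=O
F2 | step 6 | [6-(3,4-dimethoxyphenyl)-4-oxo-4H-pyran-3-yl]magnesium chloride | COc1ccc(-c2cc(=O)c([Mg]Cl)co2)cc1OC
F3 | step 6 | rac-4-[6-(3,4-dimethoxyphenyl)-4-oxo-4H-pyran-3-yl]-4-hydroxy-2,3-dimethoxycyclobut-2-en-1-one | COC1=C(OC)C(O)(c2coc(-c3ccc(OC)c(OC)c3)cc2=O)C1=O
F4 | step 6 | 2-(3,4-dimethoxyphenyl)-5,8-dihydroxy-6,7-dimethoxy-4H-chromen-4-one | COc1ccc(-c2cc(=O)c3c(O)c(OC)c(OC)c(O)c3o2)cc1OC
F5 | step 6 | 2-(3,4-dimethoxyphenyl)-5-hydroxy-6,7,8-trimethoxy-4H-chromen-4-one | COc1ccc(-c2cc(=O)c3c(O)c(OC)c(OC)c(OC)c3o2)cc1OC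
F6 | step 6 | 2-(3,4-dimethoxyphenyl)-6,7,8-trimethoxy-4-oxo-4H-chromen-5-yl trifluoromethanesulfonate | COc1ccc(-c2cc(=O)c3c(OS(=O)(=O)C(F)(F)F)c(OC)c(OC)c(OC)c3o2)cc1OC
F7 | step 7 | 1-(2-hydroxy-3,4,5-trimethoxyphenyl)ethan-1-one (purchased) | CC(=O)c1cc(OC)c(OC)c(OC)c1O
F8 | step 7 | 2-acetyl-4,5,6-trimethoxyphenyl 3,4-dimethoxybenzoate | CC(=O)c1cc(OC)c(OC)c(OC)c1OC(=O)c1ccc(OC)c(OC)c1
F9 | step 7 | 1-(3,4-dimethoxyphenyl)-3-(2-hydroxy-3,4,5-trimethoxyphenyl)propane-1,3-dione | COc1ccc(C(=O)CC(=O)c2cc(OC)c(OC)c(OC)c2O)cc1OC
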